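## Structural features

The target is a halimane-type diterpenoid ester: a 1,2,3,5,6,7,8,8a-octahydronaphthalene in which ring A (C1–C5, C10) and ring B (C5–C10) share the C5–C10 bond, and the only ring alkene, C1=C10, is trisubstituted and ends on a fusion carbon. Ring A holds the quaternary C4 (methyl and methyl ester) beside the tertiary fusion carbon C5. Ring B holds the tertiary C8 (methyl) beside the quaternary C9 (methyl and a five-carbon chain), and C9 is bonded to the sp2 carbon C10, so the two pairs of neighbouring stereocentres (C4/C5 and C8/C9) are separated by a carbon that carries no stereochemical information. The chain ends in an (E)-trisubstituted allylic formate (C13=C14, C15–OCHO); it is cleaved by base, nucleophiles and hydride and can ionise under acid, so it must be made last. The C1=C10 alkene can slip to the tetrasubstituted C5=C10 position under acid, and the C4 ester is too hindered for late exchange, so it is carried as the methyl ester throughout. The C4 ester is also cis and 1,3 to C10: an alkoxide or cation at C10 on that face stands diaxial to the ester and can close a five-membered lactone, which dictates the order of events. The real difficulty is the all-carbon quaternary C9 wedged between C8 and C10, in the correct relation to the remote C4/C5 pair, with no ring heteroatom left to steer it. The plan exploits the fact that three bonds of ring B, C7–C8, C9–C11 (from C9 to its side arm) and C5–C10, can be made in one thermal operation from a ring A cyclohexane.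

## Logic of the disconnections

32 to 31: the O15–CHO bond is cut first because the allylic formate is the most labile group. This leaves a robust primary allylic alcohol and asks only for a neutral acylation at the end.

31 to 28: the C13–CH3 and C14–C15 bonds are cut together, back to a terminal alkyne. A syn carbometalation fixes the (E) geometry by mechanism and avoids a hydride reduction that would have to tell two esters apart. The forward step must spare the C4 ester and the C1=C10 alkene.

28 to 27 to 26: the C13≡C14 bond is cut as a one-carbon homologation of an aldehyde, and the aldehyde is traced to the C13 alcohol. The side arm shrinks to three carbons; the forward steps need only mild, non-acidic conditions.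

26 to 25 to 23: the C6=C7 alkene is put back and the C13 oxygen removed, giving a triene. Its three alkenes differ in substitution (mono, cis-di, tri), so the forward steps can address them in turn, but each reagent must be chosen for that order.

23 to 21: the C1=C10 alkene is traced to loss of water from C10–OH and C1–H, because the key step leaves oxygen on C10. The forward elimination must be syn (only C1 has hydrogens syn to the oxygen; H5 is anti, C9 is quaternary) and must not ionise C10.

21 to 18: the key disconnection cuts C5–C10, C9–C11 and C7–C8. Ring B, the quaternary C9 and the C8 stereocentre disappear, leaving a cyclohexane with three stereocentres and an O-allyl group. The forward cascade demands trans-diequatorial alkenyl groups on C5 and C10, an (E)-butenyl group and the allyl group on the tertiary oxygen.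

18 to 16: the C4–CH3 bond is cut. Introducing this methyl last means the ester becomes cis to O10 only when O10 is already an ether, so no alkoxide ever faces a cis ester, and the vicinal vinyl and syn-axial allyloxy groups can steer the electrophile. The demand is face selectivity in an ester enolate alkylation.

16 to 13 and 14: the O–allyl bond is cut to a tertiary alcohol and an allyl halide. The forward etherification must outrun anionic oxy-Cope rearrangement of the alkoxide.

13 to 9 and 10: the C9–C10 bond is cut to an α-vinyl ketone and an alkenyl metal. The forward addition must go trans to the vinyl group without enolising the ketone and with retention of alkene geometry.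

9 to 7 to 2 and 6: the C5–C6 bond is cut; the vinyl group is traced to an aldol adduct of a vinyl-cation equivalent. This needs a regiodefined C5=C10 enol ether and an elimination that does not touch C5–H.

2 to 1, and 6 to 3 and 4: the C4–H bond is cut to hydride and the enone ester, which fixes the absolute configuration and the enol ether regiochemistry in one step; the selenium aldehyde comes from two commercial liquids.

## Other disconnections considered

Alternative 1: The cut is C4–C5. In the forward step the silyl ketene acetal of the ring B cyclohexenyl δ-lactone A2 undergoes an Ireland–Claisen ring contraction to the bicyclic acid A1, closing ring A and moving the alkene from C5=C10 to C1=C10. In its favour, the alkene arrives at C1=C10 without any tertiary alcohol to remove, C4 and C5 are set together through a ring-constrained ketene acetal, and the complete side chain is already in place. On alkene placement and on the endgame it is better than the chosen plan. Against it, the C8/C9 pair, which is the hard part of the molecule, must already exist in A2 and has to be made enantioselectively by separate chemistry. The lactone must react through a boat-like transition state. The carbinol centre at C1 becomes an extra stereocentre to control, and the new bond joins a quaternary C4 to a C5 flanked by the quaternary-substituted C10. Mechanistically both plans are sigmatropic and suprafacial, but this step builds one bond and two stereocentres where 18 to 21 builds three bonds and four. Counting the synthesis of ring B, it is expected to be longer.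

Alternative 2: The cut is C5–C6. In the forward step Me2AlCl promotes a type-two carbonyl-ene reaction of the aldehyde A4 with the ring A C5=C10 alkene, giving the C6 alcohol A3 with the alkene shifted to C1=C10. In its favour, the reaction runs at low temperature, the ene regiochemistry is unambiguous (C4 has no hydrogen), and the alkene again lands at C1=C10 directly. On mildness and alkene placement it is better than the chosen plan, and on ene regiocontrol it is its equal. Against it, the C6 hydroxyl must be removed afterwards. The C8/C9 pair sits on an acyclic tether in A4 and needs its own stereocontrolled synthesis. The new C5 centre is set relative to C4 only by the small difference between a methyl and an ester group. Structurally this plan leaves the quaternary C9 problem untouched, whereas the cascade from 18 solves it. In step count the two should be similar once the deoxygenation and the tether synthesis are included.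

Alternative 3: The cut is C9–C10. In the forward step a zerovalent palladium catalyst inserts into the ring A enol triflate A6; 6-exo carbopalladation of the tethered C9=C11 alkene forms the quaternary C9 and ring B, and β-hydride elimination toward the silyloxy carbon followed by hydrolysis gives the aldehyde A5. In its favour, it is catalytic, it makes the quaternary centre and the ring together, it keeps C1=C10 exactly where the triflate was, and the only β-hydrogens are on C12, so the elimination is clean. On alkene placement and on mass efficiency it is better than the chosen plan. Against it, the C9 configuration depends on a conformational preference of the tether that is not obviously large. C8 must be installed separately in a 1,4-relation to C5, and the C4/C5 pair must be made first. The chain still has to be extended by three carbons from A5, which is about the same work as from 23. Mechanistically it is stepwise and catalyst-bound, so ligand tuning is available, which the thermal cascade lacks. It controls two stereo elements independently, where the chosen plan relays all four from one pair of centres.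

Key step: step 8

Assumptions and remarks on the chemistry:
- Halimane numbering is used for ring and chain atoms in all intermediates (C4 is the ester-bearing carbon, C5 and C10 become the ring fusion, C11–C15 the side arm).
- (R)-DTBM-SEGPHOS is taken to deliver hydride to the face of C4 that gives the (1R) ester 2; if the sense is reversed on this β-ester enone, the (S) ligand is used and nothing else changes.
- The configurations of 18 and 21 were checked against a chair oxy-Cope, outer-face Claisen and suprafacial ene sequence and against 32. They are mutually consistent and need no correction.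
- One label does need correcting: the lithium reagent that keeps the geometry of (E)-10 is (Z)-but-2-en-2-yllithium by the sequence rules, because Li ranks below CH3. The group is (E) again once bonded to C10.

## Route

Step 1
Reactants: 1 methyl 3-oxocyclohex-1-ene-1-carboxylate
Product: 2 methyl (1R)-3-{[dimethyl(phenyl)silyl]oxy}cyclohex-2-ene-1-carboxylate
Conditions: Cu(OAc)2·H2O (cat.), (R)-DTBM-SEGPHOS (cat.), PhMe2SiH, PhMe, −20 °C
Reagents that add atoms: dimethyl(phenyl)silane, C[SiH](C)c1ccccc1
Why: Copper hydride asymmetric conjugate reduction of a β,β-disubstituted cyclic enone; hydride goes to C4 (β to the ketone, the stronger acceptor) and the copper enolate is silylated, so the C5=C10 enol ether forms regiospecifically. The ligand sets C4, which serves only as a relay centre for C5 and C10.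

Step 2
Reactants: 3 benzeneselenenyl chloride; 4 ethyl vinyl ether
Product: 6 (phenylselanyl)acetaldehyde, via chloro ether 5 (not isolated)
Conditions: CH2Cl2, −78 °C; then aq. NaHCO3, 0 °C
Reagents that add atoms: water, O
Why: Markovnikov selenenylation of the enol ether gives the α-chloro ether, which hydrolyses on work-up to the aldehyde, a vinyl-cation equivalent.

Step 3
Reactants: 2 silyl enol ether; 6 (phenylselanyl)acetaldehyde
Product: 7 methyl (1R,2R)-2-[1-hydroxy-2-(phenylselanyl)ethyl]-3-oxocyclohexane-1-carboxylate (both carbinol epimers)
Conditions: BF3·OEt2, CH2Cl2, −78 °C; aq. NaHCO3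
Reagents that add atoms: (phenylselanyl)acetaldehyde 6, O=CC[Se]c1ccccc1
Why: Mukaiyama aldol addition at C5 without a basic enolate, so the ester α-hydrogen at C4 is safe. The aldehyde enters anti to the C4 ester, and C5 stays epimerisable toward the trans-diequatorial arrangement; the carbinol centre is lost in step 4.

Step 4
Reactants: 7 β-hydroxy selenide
Product: 9 methyl (1R,2S)-2-ethenyl-3-oxocyclohexane-1-carboxylate, via mesylate 8 (not isolated)
Conditions: MsCl, Et3N, CH2Cl2, 0 °C
Reagents that add atoms: none
Why: Mesylation, then selenium-assisted anti-elimination through a seleniranium ion, releases the vinyl group regiospecifically (vinylation of a ketone through a β-hydroxy selenide). The vinyl group settles trans to the ester; prompt work-up avoids migration of the alkene into conjugation.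

Step 5
Reactants: 9 α-vinyl ketone; 10 (E)-2-bromobut-2-ene
Product: 13 methyl (1R,2S,3R)-3-[(2E)-but-2-en-2-yl]-2-ethenyl-3-hydroxycyclohexane-1-carboxylate, via butenyllithium 11 (not isolated), via butenylcerium dichloride 12 (not isolated)
Conditions: 10, t-BuLi (2 equiv.), Et2O, −78 °C; CeCl3, THF, −78 °C; then 9, −78 °C; aq. NH4Cl
Reagents that add atoms: (E)-2-bromobut-2-ene 10, C/C=C(\C)Br
Why: Br/Li exchange with retention, transmetalation to the weakly basic organocerium reagent and equatorial 1,2-addition trans to the equatorial vinyl group set C10 (oxygen axial, cis to vinyl). The ester is trans to the new alkoxide and cannot lactonise.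

Step 6
Reactants: 13 tertiary carbinol; 14 allyl bromide
Product: 16 methyl (1R,2S,3R)-3-[(2E)-but-2-en-2-yl]-2-ethenyl-3-(prop-2-en-1-yloxy)cyclohexane-1-carboxylate, via potassium alkoxide 15 (not isolated)
Conditions: KH, allyl bromide (excess, present from the start), THF, 0 °C
Reagents that add atoms: allyl bromide 14, C=CCBr
Why: Williamson etherification of the tertiary potassium alkoxide; with the halide present, no crown ether and 0 °C, O-alkylation should outrun anionic oxy-Cope rearrangement.

Step 7
Reactants: 16 allyl ether ester
Product: 18 methyl (1S,2S,3R)-3-[(2E)-but-2-en-2-yl]-2-ethenyl-1-methyl-3-(prop-2-en-1-yloxy)cyclohexane-1-carboxylate, via lithium enolate 17 (not isolated)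
Conditions: LiN(iPr)2, THF, −78 °C; MeI, DMPU, −78 to −20 °C
Reagents that add atoms: iodomethane, CI
Why: Ester enolate alkylation; MeI should approach C4 anti to the vicinal vinyl group and away from the syn-axial allyloxy group on C10, so the methyl ends trans to vinyl and the ester cis to O10. No alkoxide is present when this cis relationship is created, so the lactone cannot form.

Step 8
Reactants: 18 dialkenylcyclohexyl allyl ether
Product: 21 methyl (1S,4aR,5S,6R,8aS)-4a-hydroxy-1,5,6-trimethyl-5-(prop-2-en-1-yl)-1,2,3,4,4a,5,6,8a-octahydronaphthalene-1-carboxylate, via allyl enol ether 19 (not isolated), via cyclodecenone 20 (not isolated)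
Conditions: PhMe (degassed, dilute), sealed silanised vessel, 200–220 °C
Reagents that add atoms: none
Why: Heating starts a chair oxy-Cope rearrangement of the diene C8=C9–C10–C5–C6=C7 with both alkenyl groups equatorial, which breaks C5–C10, forms C7–C8 and gives the ten-membered allyl enol ether 19 with both ring alkenes trans to the ring. The allyl group then moves from oxygen to C9 by a chair Claisen shift, forming C9–C11 and the C10 ketone 20. The ketone and the C5=C6 alkene face each other across the ring and undergo a transannular carbonyl-ene reaction (C10–C5 bond, a C7 hydrogen to oxygen), which closes the six-membered ring B as a trans-fused decalinol. The closest known reaction type is the thermal oxy-Cope, Claisen and ene cascade of 1,2-dialkenylcyclohexyl allyl ethers to decalinols with a quaternary carbon beside the carbinol. C8 is set by the chair geometry and the (E)-butenyl group (methyl pseudo-equatorial), and C9 by allyl delivery to the outer face of the enol ether, the inner face being blocked by the ring. C5 and C10 re-form on the faces from which they separated, since the tetrasubstituted enol ether cannot turn through the ring, so the planar chirality fixed by C5 and C10 of 18 is relayed to all four centres. The step needs chair over boat in the first shift, secured by the diequatorial alkenyl groups. It also needs a single ene regiochemistry, secured because the alternative closure to a five–seven skeleton would require a hydrogen on the quaternary C4.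

Step 9
Reactants: 21 decalinol
Product: 23 methyl (1S,5S,6R,8aR)-1,5,6-trimethyl-5-(prop-2-en-1-yl)-1,2,3,5,6,8a-hexahydronaphthalene-1-carboxylate, via sulfamate salt 22 (not isolated)
Conditions: MeO2CN(−)SO2N(+)Et3 (Burgess reagent), PhH, 25 to 50 °C
Reagents that add atoms: none
Why: Burgess dehydration is a syn-elimination through the sulfamate ester; the only hydrogens syn to the C10 oxygen are on C1 (H5 is anti, C9 is quaternary), so the alkene should form at C1=C10.

Step 10
Reactants: 23 triene ester
Product: 25 methyl (1S,5S,6R,8aR)-5-(3-hydroxypropyl)-1,5,6-trimethyl-1,2,3,5,6,8a-hexahydronaphthalene-1-carboxylate, via alkylborane 24 (not isolated)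
Conditions: 9-BBN, THF, 0 °C to rt; then H2O2, aq. NaOH, 0 °C
Reagents that add atoms: hydrogen peroxide, OO
Why: 9-BBN hydroborates the monosubstituted alkene far faster than the cis-disubstituted C6=C7 or trisubstituted C1=C10 alkene and does not reduce the ester; oxidation gives the anti-Markovnikov alcohol at C13.

Step 11
Reactants: 25 dienyl alcohol
Product: 26 methyl (1S,5S,6R,8aR)-5-(3-hydroxypropyl)-1,5,6-trimethyl-1,2,3,5,6,7,8,8a-octahydronaphthalene-1-carboxylate
Conditions: H2 (1 atm), RhCl(PPh3)3 (cat.), PhH/EtOH, rt
Reagents that add atoms: none
Why: Homogeneous hydrogenation with RhCl(PPh3)3 reduces the disubstituted C6=C7 alkene and leaves the hindered trisubstituted C1=C10 alkene, without double-bond migration; no stereocentre is created.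

Step 12
Reactants: 26 alcohol
Product: 27 methyl (1S,5S,6R,8aR)-1,5,6-trimethyl-5-(3-oxopropyl)-1,2,3,5,6,7,8,8a-octahydronaphthalene-1-carboxylate
Conditions: Dess–Martin periodinane, NaHCO3, CH2Cl2, 0 °C to rt
Reagents that add atoms: none
Why: Dess–Martin oxidation of the primary alcohol under buffered conditions that do not isomerise the C1=C10 alkene.

Step 13
Reactants: 27 aldehyde
Product: 28 methyl (1S,5S,6R,8aR)-5-(but-3-yn-1-yl)-1,5,6-trimethyl-1,2,3,5,6,7,8,8a-octahydronaphthalene-1-carboxylate
Conditions: MeC(O)C(N2)P(O)(OMe)2, K2CO3, MeOH, 0 °C to rt
Reagents that add atoms: dimethyl (1-diazo-2-oxopropyl)phosphonate, CC(=O)C(=[N+]=[N-])P(=O)(OC)OC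
Why: Seyferth–Gilbert homologation with the Ohira–Bestmann reagent adds C14 as a terminal alkyne; the mild carbonate/methanol medium leaves the hindered C4 ester alone.

Step 14
Reactants: 28 alkyne
Product: 31 methyl (1S,5S,6R,8aR)-5-[(3E)-5-hydroxy-3-methylpent-3-en-1-yl]-1,5,6-trimethyl-1,2,3,5,6,7,8,8a-octahydronaphthalene-1-carboxylate, via alkenylalane 29 (not isolated), via lithium alanate 30 (not isolated)
Conditions: Me3Al, Cp2ZrCl2, CH2Cl2, 0 °C to rt; evaporate; n-BuLi, hexane/THF, −78 to 0 °C; (CH2O)n, rt
Reagents that add atoms: trimethylaluminium, C[Al](C)C; formaldehyde (from paraformaldehyde), C=O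
Why: Zirconium-catalysed syn-carboalumination (Negishi) puts methyl on C13 and aluminium on C14, and the derived alanate is hydroxymethylated with retention, so the alkene is (E) by mechanism. No hydride is used, so the C4 ester is not at risk of reduction.

Step 15
Reactants: 31 allylic alcohol
Product: 32 methyl (1S,5S,6R,8aR)-5-[(3E)-5-(formyloxy)-3-methylpent-3-en-1-yl]-1,5,6-trimethyl-1,2,3,5,6,7,8,8a-octahydronaphthalene-1-carboxylate (CNP0188193.1)
Conditions: HCO2H, DCC, DMAP (cat.), CH2Cl2, 0 °C
Reagents that add atoms: formic acid, O=CO
Why: Steglich-type formylation of the primary allylic alcohol under neutral conditions that spare the allylic C–O bond and the ring alkene.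

## Compound list

1 | methyl 3-oxocyclohex-1-ene-1-carboxylate | COC(=O)C1=CC(=O)CCC1 | starting material
2 | methyl (1R)-3-{[dimethyl(phenyl)silyl]oxy}cyclohex-2-ene-1-carboxylate | COC(=O)[C@@H]1CCCC(O[Si](C)(C)c2ccccc2)=C1 | intermediate
3 | benzeneselenenyl chloride | Cl[Se]c1ccccc1 | starting material
4 | ethyl vinyl ether | C=COCC | starting material
5 | (2-chloro-2-ethoxyethyl)(phenyl)selane (racemic) | CCOC(Cl)C[Se]c1ccccc1 | intermediate (not isolated)
6 | (phenylselanyl)acetaldehyde | O=CC[Se]c1ccccc1 | intermediate
7 | methyl (1R,2R)-2-[1-hydroxy-2-(phenylselanyl)ethyl]-3-oxocyclohexane-1-carboxylate (side chain trans to ester; both carbinol epimers) | COC(=O)[C@@H]1CCCC(=O)[C@H]1C(O)C[Se]c1ccccc1 | intermediate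
8 | methyl (1R,2R)-2-[1-(methanesulfonyloxy)-2-(phenylselanyl)ethyl]-3-oxocyclohexane-1-carboxylate | COC(=O)[C@@H]1CCCC(=O)[C@H]1C(OS(C)(=O)=O)C[Se]c1ccccc1 | intermediate (not isolated)
9 | methyl (1R,2S)-2-ethenyl-3-oxocyclohexane-1-carboxylate (vinyl trans to ester) | COC(=O)[C@@H]1CCCC(=O)[C@H]1C=C | intermediate
10 | (E)-2-bromobut-2-ene | C/C=C(\C)Br | starting material
11 | (Z)-but-2-en-2-yllithium (geometry of 10 retained, methyl groups cis) | C/C=C(\C)[Li] | intermediate (not isolated)
12 | dichloro[(E)-but-2-en-2-yl]cerium | C/C=C(\C)[Ce](Cl)Cl | intermediate (not isolated)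
13 | methyl (1R,2S,3R)-3-[(2E)-but-2-en-2-yl]-2-ethenyl-3-hydroxycyclohexane-1-carboxylate (OH cis to vinyl, trans to ester) | COC(=O)[C@@H]1CCC[C@](O)(/C(C)=C/C)[C@H]1C=C | intermediate
14 | allyl bromide (3-bromoprop-1-ene) | C=CCBr | starting material
15 | potassium alkoxide of 13 | COC(=O)[C@@H]1CCC[C@]([O-])(/C(C)=C/C)[C@H]1C=C.[K+] | intermediate (not isolated)
16 | methyl (1R,2S,3R)-3-[(2E)-but-2-en-2-yl]-2-ethenyl-3-(prop-2-en-1-yloxy)cyclohexane-1-carboxylate | COC(=O)[C@@H]1CCC[C@](OCC=C)(/C(C)=C/C)[C@H]1C=C | intermediate
17 | lithium enolate of 16 (C4 planar) | COC(O[Li])=C1CCC[C@](OCC=C)(/C(C)=C/C)[C@H]1C=C | intermediate (not isolated)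
18 | methyl (1S,2S,3R)-3-[(2E)-but-2-en-2-yl]-2-ethenyl-1-methyl-3-(prop-2-en-1-yloxy)cyclohexane-1-carboxylate (ester, vinyl and O-allyl all cis) | COC(=O)[C@@]1(C)CCC[C@](OCC=C)(/C(C)=C/C)[C@H]1C=C | intermediate (key-step precursor)
19 | methyl (1S,2E,5R,6Z)-1,5,6-trimethyl-7-(prop-2-en-1-yloxy)cyclodeca-2,6-diene-1-carboxylate (both ring alkenes trans to the ring) | COC(=O)[C@@]1(C)CCC/C(OCC=C)=C(C)/[C@H](C)C/C=C/1 | intermediate (not isolated)
20 | methyl (1S,2E,5R,6S)-1,5,6-trimethyl-7-oxo-6-(prop-2-en-1-yl)cyclodec-2-ene-1-carboxylate | COC(=O)[C@@]1(C)CCCC(=O)[C@@](C)(CC=C)[C@H](C)C/C=C/1 | intermediate (not isolated)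
21 | methyl (1S,4aR,5S,6R,8aS)-4a-hydroxy-1,5,6-trimethyl-5-(prop-2-en-1-yl)-1,2,3,4,4a,5,6,8a-octahydronaphthalene-1-carboxylate (10-OH trans to H5, cis to the C4 ester and to the C9 allyl group) | COC(=O)[C@@]1(C)CCC[C@@]2(O)[C@H]1C=C[C@@H](C)[C@]2(C)CC=C | intermediate (key-step product)
22 | triethylammonium salt of the C10 N-(methoxycarbonyl)sulfamate ester of 21 | COC(=O)[C@@]1(C)CCC[C@@]2(OS(=O)(=O)[N-]C(=O)OC)[C@H]1C=C[C@@H](C)[C@]2(C)CC=C.CC[NH+](CC)CC | intermediate (not isolated)
23 | methyl (1S,5S,6R,8aR)-1,5,6-trimethyl-5-(prop-2-en-1-yl)-1,2,3,5,6,8a-hexahydronaphthalene-1-carboxylate | COC(=O)[C@@]1(C)CCC=C2[C@H]1C=C[C@@H](C)[C@]2(C)CC=C | intermediate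
24 | B-alkyl-9-borabicyclo[3.3.1]nonane from 23 (boron on C13) | COC(=O)[C@@]1(C)CCC=C2[C@H]1C=C[C@@H](C)[C@]2(C)CCCB1C2CCCC1CCC2 | intermediate (not isolated)
25 | methyl (1S,5S,6R,8aR)-5-(3-hydroxypropyl)-1,5,6-trimethyl-1,2,3,5,6,8a-hexahydronaphthalene-1-carboxylate | COC(=O)[C@@]1(C)CCC=C2[C@H]1C=C[C@@H](C)[C@]2(C)CCCO | intermediate
26 | methyl (1S,5S,6R,8aR)-5-(3-hydroxypropyl)-1,5,6-trimethyl-1,2,3,5,6,7,8,8a-octahydronaphthalene-1-carboxylate | COC(=O)[C@@]1(C)CCC=C2[C@H]1CC[C@@H](C)[C@]2(C)CCCO | intermediate
27 | methyl (1S,5S,6R,8aR)-1,5,6-trimethyl-5-(3-oxopropyl)-1,2,3,5,6,7,8,8a-octahydronaphthalene-1-carboxylate | COC(=O)[C@@]1(C)CCC=C2[C@H]1CC[C@@H](C)[C@]2(C)CCC=O | intermediate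
28 | methyl (1S,5S,6R,8aR)-5-(but-3-yn-1-yl)-1,5,6-trimethyl-1,2,3,5,6,7,8,8a-octahydronaphthalene-1-carboxylate | COC(=O)[C@@]1(C)CCC=C2[C@H]1CC[C@@H](C)[C@]2(C)CCC#C | intermediate
29 | (E)-alkenyl(dimethyl)alane from 28 (methyl on C13, aluminium on C14) | COC(=O)[C@@]1(C)CCC=C2[C@H]1CC[C@@H](C)[C@]2(C)CC/C(C)=C/[Al](C)C | intermediate (not isolated)
30 | lithium (E)-alkenyl(butyl)dimethylalanate from 29 | COC(=O)[C@@]1(C)CCC=C2[C@H]1CC[C@@H](C)[C@]2(C)CC/C(C)=C/[Al-](C)(C)CCCC.[Li+] | intermediate (not isolated)
31 | methyl (1S,5S,6R,8aR)-5-[(3E)-5-hydroxy-3-methylpent-3-en-1-yl]-1,5,6-trimethyl-1,2,3,5,6,7,8,8a-octahydronaphthalene-1-carboxylate | COC(=O)[C@@]1(C)CCC=C2[C@H]1CC[C@@H](C)[C@]2(C)CC/C(C)=C/CO | intermediate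
32 | methyl (1S,5S,6R,8aR)-5-[(3E)-5-(formyloxy)-3-methylpent-3-en-1-yl]-1,5,6-trimethyl-1,2,3,5,6,7,8,8a-octahydronaphthalene-1-carboxylate | COC(=O)[C@@]1(C)CCC=C2[C@H]1CC[C@@H](C)[C@]2(C)CC/C(C)=C/COC=O | target

## Step count and least certain steps

Total step count: 15. Longest linear sequence: 14 steps from 1 (steps 1 and 3–15); step 2 is a one-step reagent preparation.

Step 8 (key step). The cascade is most likely to stall after the Claisen shift, because the ene closure must join C10 and C5, each flanked by a quaternary carbon (C9 and C4). Forcing it by longer heating invites loss of methanol between the diaxial C10 hydroxyl and the C4 ester of the product, and a boat oxy-Cope pathway could leak diastereomers. Fallback: the thermolysis of 18 is stopped at lower temperature once 18 is consumed, the ketone 20 is isolated, and ring B is closed by a Lewis-acid transannular carbonyl-ene reaction (Me2AlCl, CH2Cl2, −78 °C, cold quench). This sets out from 18, passes through isolated 20 and returns at 21; it makes no new compound.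

Step 7. Methylation could occur on the wrong face of the enolate. Relief of allylic strain may put the vinyl group axial, and in that conformer the face anti to vinyl is shielded by the axial butenyl group on C10, so the preference is not guaranteed. Fallback: the approach changes from alkylating the ether to alkylating the carbinol. From 13, the alkoxide–enolate dianion (LiN(iPr)2, 2.2 equiv.) is methylated, and the wanted epimer, with its ester now cis to the lithium alkoxide, closes spontaneously to the bridged lactone 5-[(2E)-but-2-en-2-yl]-8-ethenyl-1-methyl-6-oxabicyclo[3.2.1]octan-7-one F1. The wrong epimer cannot close and is removed as the hydroxy ester, so the lactone both proves and purifies the C4 configuration. Saponification (KOH, aq. MeOH) gives the potassium hydroxy-carboxylate F2. O-allylation in THF (KH, allyl bromide; carboxylates are poor nucleophiles there) and acidification give the allyl ether acid F3, and Me3SiCHN2 returns the route at 18.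

Step 9. The sulfamate may ionise at C10 faster than it eliminates. The cation could then be captured by the syn-diaxial ester carbonyl (lactone formation with loss of the O-methyl group), lose the allylic H5 to give a conjugated diene, or suffer a 1,2-shift from C9. Fallback: the ester is taken out of play before dehydration. From 21 (or from its lactone, which converges), LiAlH4 gives the diol 4-(hydroxymethyl) decalinol F4 and TBSCl/imidazole protects the primary hydroxyl as the silyl ether F5. Burgess dehydration then gives the triene silyl ether F6 and Bu4NF the triene alcohol F7. Oxidation with TEMPO/PhI(OAc)2 in aqueous MeCN gives the triene acid F8, and Me3SiCHN2 returns the route at 23.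

Step 14. The hindered ester may still be attacked when n-BuLi is added to form the alanate, or capture of formaldehyde may be inefficient. Fallback: the alkene is built by olefination instead of carbometalation. From 28, hydration with Ph3PAuNTf2 (cat.) in aqueous MeOH gives the methyl ketone F9. Horner–Wadsworth–Emmons reaction (triethyl phosphonoacetate, NaH, THF) gives the (E)-enoate F10 after removal of the (Z) isomer. iBu2AlH at −78 °C reduces the unhindered conjugated ester in preference to the neopentyl C4 ester and returns the route at 31.

Step 6. The potassium alkoxide 15 could undergo anionic oxy-Cope rearrangement before it is alkylated. It could also remove the syn-diaxial C4 hydrogen, which would lead to epimerisation at C4 followed by lactonisation or C-allylation. Fallback: etherification without a free alkoxide. From 13, zerovalent-palladium-catalysed allylation with allyl tert-butyl carbonate (Pd2(dba)3, dppb, THF, 65 °C), a method that tolerates hindered tertiary alcohols, returns the route at 16; it makes no new compound.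

## Further compounds

F0 | step 8 | none | none
F1 | step 7 | 5-[(2E)-but-2-en-2-yl]-8-ethenyl-1-methyl-6-oxabicyclo[3.2.1]octan-7-one (lactone between the C4 carbonyl and O10) | O=C1O[C@]2(/C(C)=C/C)CCC[C@@]1(C)[C@@H]2C=C
F2 | step 7 | potassium 3-[(2E)-but-2-en-2-yl]-2-ethenyl-3-hydroxy-1-methylcyclohexane-1-carboxylate (configuration of 18) | [K+].[O-]C(=O)[C@@]1(C)CCC[C@](O)(/C(C)=C/C)[C@H]1C=C
F3 | step 7 | 3-[(2E)-but-2-en-2-yl]-2-ethenyl-1-methyl-3-(prop-2-en-1-yloxy)cyclohexane-1-carboxylic acid (configuration of 18) | OC(=O)[C@@]1(C)CCC[C@](OCC=C)(/C(C)=C/C)[C@H]1C=C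
F4 | step 9 | 4-(hydroxymethyl) analogue of 21 (diol) | OC[C@@]1(C)CCC[C@@]2(O)[C@H]1C=C[C@@H](C)[C@]2(C)CC=C
F5 | step 9 | primary tert-butyldimethylsilyl ether of F4 | CC(C)(C)[Si](C)(C)OC[C@@]1(C)CCC[C@@]2(O)[C@H]1C=C[C@@H](C)[C@]2(C)CC=C
F6 | step 9 | silyl ether of the 1(10),6-diene carrying the C9 allyl group | CC(C)(C)[Si](C)(C)OC[C@@]1(C)CCC=C2[C@H]1C=C[C@@H](C)[C@]2(C)CC=C
F7 | step 9 | primary alcohol corresponding to 23 | OC[C@@]1(C)CCC=C2[C@H]1C=C[C@@H](C)[C@]2(C)CC=C
F8 | step 9 | carboxylic acid corresponding to 23 | OC(=O)[C@@]1(C)CCC=C2[C@H]1C=C[C@@H](C)[C@]2(C)CC=C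
F9 | step 14 | methyl (1S,5S,6R,8aR)-1,5,6-trimethyl-5-(3-oxobutyl)-1,2,3,5,6,7,8,8a-octahydronaphthalene-1-carboxylate | COC(=O)[C@@]1(C)CCC=C2[C@H]1CC[C@@H](C)[C@]2(C)CCC(C)=O
F10 | step 14 | ethyl (2E)-enoate from F9 (C13=C14, ethyl ester at C15) | COC(=O)[C@@]1(C)CCC=C2[C@H]1CC[C@@H](C)[C@]2(C)CC/C(C)=C/C(=O)OCC
F0 | step 6 | none | none
A1 | alternative 1 | bicyclic C4 carboxylic acid with the silyl-protected side chain | OC(=O)[C@@]1(C)CCC=C2[C@H]1CC[C@@H](C)[C@]2(C)CC/C(C)=C/CO[Si](C)(C)C(C)(C)C
A2 | alternative 1 | 3-methyl-6-(cyclohex-1-enyl) δ-lactone (C4 epimers; carbinol C1 configured for suprafacial transfer to C5) | CC1CC[C@@H](OC1=O)C2=CCC[C@@H](C)[C@]2(C)CC/C(C)=C/CO[Si](C)(C)C(C)(C)C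
A3 | alternative 2 | bicyclic C6 alcohol (C6 epimer inconsequential) | COC(=O)[C@@]1(C)CCC=C2[C@H]1[C@@H](O)C[C@@H](C)[C@]2(C)CC/C(C)=C/CO[Si](C)(C)C(C)(C)C
A4 | alternative 2 | ring A cyclohexene (C5=C10) carrying the C9/C8 tether that ends in the C6 aldehyde | COC(=O)[C@@]1(C)CCCC(=C1)[C@@](C)(CC/C(C)=C/CO[Si](C)(C)C(C)(C)C)[C@H](C)CC=O
A5 | alternative 3 | bicyclic C12 aldehyde | COC(=O)[C@@]1(C)CCC=C2[C@H]1CC[C@@H](C)[C@]2(C)CC=O
A6 | alternative 3 | ring A enol triflate (C10–OTf, C1=C10) with the (E)-C9=C11 allylic silyl ether tether | COC(=O)[C@@]1(C)CCC=C(OS(=O)(=O)C(F)(F)F)[C@H]1CC[C@@H](C)/C(C)=C/CO[Si](C)(C)C(C)(C)C
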